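Atom labels follow isochroman-1-one numbering: unit A (unprimed) carries the ether on C4, unit B (primed) carries the free 4'-OH. Compound numbers are those of the steps and of the compound list.

## Analysis of the target

- The target 33 (CNP0139537.5) consists of two 3-methyl-3,4-dihydroisocoumarin units. Ring A carries 6-OH, 7-OMe and 8-OH; ring B carries 7'-OMe, 8'-OH and a free secondary 4'-OH on the lactone ring.
- The units are joined by one ether bond, from the benzylic carbon C4 of unit A to the aromatic carbon C6' of unit B.
- There are four stereocentres, C3/C4 and C3'/C4', each pair (3R,4S). Methyl and oxygen are trans on each lactone ring, which is the erythro (anti) arrangement in the open hydroxy acid. Both pairs are identical, so one chiral source and one method of stereocontrol serve both halves.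
- Sensitive groups: the C4–O–C6' bond is a secondary benzylic aryl ether on an electron-rich ring, so it can ionise in acid and is open to hydrogenolysis. The 4'-hydroxy lactone can translactonise to a five-membered phthalide under base. The polyphenolic rings are easily oxidised, and two aryl methyl ethers must stay while every other oxygen is freed.
- The hard part is the C4–O–C6' ether. Making it by substitution would need a defined steric course at a hindered, ionisable benzylic carbon next to a stereocentre, with a phenol flanked by a methoxy group. Both benzene rings are also penta- or hexasubstituted.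
- The strategy rests on ring B. It is hexasubstituted (C4a', C5', C6', C7', C8', C8a'), and the ether oxygen sits on C6' next to the only unsubstituted carbon, C5'. A C5'–C6' unit with H on C5' and O on C6' is an alkynyl ether, so ring B can be grown around the oxygen of the C4 alcohol and the C4–O bond never has to be made by substitution.

## Retrosynthetic reasoning

**Lactones and protecting groups (33 ⇐ 32 ⇐ 31).** The last bonds cut are C1–O2 and C1'–O2' together with the O-protecting groups. Target 33 comes from silyl ether 32, and 32 from the open bis(methyl ester) 31. The esters are kept open because they tolerate ring construction. With the C4' oxygen silylated, only the C3' hydroxyl can reach the ring B ester, so the six-membered lactone forms and the phthalide cannot. The silyl group is tert-butyldiphenylsilyl so that it outlasts the acetals in acid. The forward step must strip five acetals and close two lactones without ionising the C4–O bond.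

**Ring A carboxyl carbon (31 ⇐ 30 ⇐ 29).** The C8a–C1 bond is cut back to bromide 30 and then to the unfunctionalised arene 29. This carbon has to come late. An ester ortho to the benzylic alkoxide used on the way to 14 would close a phthalide, and an aryl bromide would not survive the alkyllithium used there. In 29 the aryl ring of unit A bears its three oxygens symmetrically, so its two free positions are equivalent. The only competitor for the halogen is the single, crowded C5'–H of ring B.

**Ring B (29 ⇐ 27 + 14).** This is the key disconnection. C4a'–C5' and C6'–C7' are cut, and a lactone bridge is added back across C4a' and C7'. That opens the benzoate ring to the 2-pyrone 27 and the terminal alkynyl ether 14. Pyrone 27 supplies C7' with its methoxy group, C8' with its protected oxygen, C8a' with the ester that becomes C1', and C4a' with the unit B side chain. Alkyne 14 supplies C5'–H and C6' with the ether oxygen already bonded to C4. All six substituents of ring B are thus placed by the two partners, and the forward reaction only has to form two C–C bonds and aromatise by decarboxylation.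

**Alkynyl ether (14 ⇐ 11 ⇐ 10).** The O–C(sp) bond is traced through the dichlorovinyl ether 11 to the benzylic alcohol 10. The alcohol oxygen acts as the nucleophile towards a two-carbon electrophile, so the configuration at C4 set in 10 is carried through unchanged.

**Unit A alcohol (10 ⇐ 9 ⇐ 7 + 3; 7 ⇐ 5 ⇐ 4).** The C4 stereocentre is cut back to ketone 9, whose α-acetal oxygen allows a chelation-controlled hydride delivery to the erythro alcohol. Ketone 9 is split at the aryl–carbonyl bond into aryl iodide 7 and amide 3. The iodide comes from 4 through its bis-acetal 5. The position to be functionalised in 4 is para to the methoxy group and meta to both hydroxyls, so electrophilic substitution cannot reach it. A sterically governed C–H borylation is used instead, followed by replacement of boron by iodine.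

**Pyrone (27 ⇐ 26 ⇐ 21 + 24; 24 ⇐ 23 ⇐ 22).** The pyrone is cut at C4–C5 and O1–C2. This gives the β-keto ester 21, which brings C5, C6, the ester and the side chain, and the three-carbon acid chloride 24, which brings C2, C3 with its methoxy group, and C4. The half-ester chloride 24 is used instead of the corresponding diacid dichloride. With it, acylation and ring closure run under basic conditions and release no hydrogen chloride, so the acetal and silyl groups of 21 survive. Chloride 24 comes from diester 22 through half-acid 23.

**Unit B side chain (21 ⇐ 19 ⇐ 17 ⇐ 16 ⇐ 15 ⇐ 3 ⇐ 2 ⇐ 1).** Keto ester 21 is cut between C2 and C3 to acid 19. Its carboxyl group is traced to a 2-furyl group in 17, which tolerates the organometallic and hydride steps. The C4' stereocentre is again set by chelation-controlled reduction, of furyl ketone 15 to 16, before silylation. Ketone 15 and ketone 9 both come from the same amide 3, made in two steps from 1 through 2. One building block and one mode of stereocontrol thus give both erythro pairs.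

## Alternatives that were turned down

**Alternative 1: photoenol hetero-Diels–Alder closure of the unit A lactone ring.**
- Disconnection: C3–C4 and C1–O2 of unit A.
- Forward key step: the o-(aryloxymethyl)benzaldehyde A2 is irradiated; 1,5-hydrogen transfer gives an E-dienol, which adds acetaldehyde A3 across C4 and the formyl carbon to give lactol A1.
- For: the complete unit B lactone is attached by simple O-alkylation at a primary benzylic carbon, the last ring forms in one step, and the route is more convergent than the chosen one.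
- Against: the step creates C3 and C4 in an intermolecular photocycloaddition to an unactivated aliphatic aldehyde, which is a poor hetero-dienophile for photoenols. Only the remote centres of unit B could bias the absolute sense, so mixtures of the trans and cis lactols in both enantiomeric series are likely. A3 and the benzyl aryl ether of A2 also absorb and can react on their own.
- Comparison: alternative 1 is stronger on convergence and step count. The chosen route instead sets all four centres before the union by substrate-controlled reductions, and its key step creates no stereocentre.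

**Alternative 2: late twofold C–H hydroxylation at C8 and C8'.**
- Disconnection: the C8–O and C8'–O bonds.
- Forward key step: the 8,8'-dideoxy bis-lactone A5 is oxygenated at the one C–H ortho to each lactone carbonyl by carbonyl-directed ruthenium-catalysed metalation and oxidation, giving diacetate A4.
- For: the aromatic precursors lose one oxygen each and become much simpler, and the position of attack is fixed by the directing carbonyl.
- Against: the lactone carbonyl is a weak directing group. The C–H bonds to be broken are flanked by a methoxy group. Such oxidations run in strongly acidic, strongly oxidising media, in which the benzylic C4–O ether can ionise and the electron-rich rings over-oxidise. Two such events must succeed on one advanced molecule, and the C4–O–C6' ether still has to be made by substitution at C4.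
- Comparison: alternative 2 is stronger on starting-material simplicity. The chosen route brings both oxygens in with 4 and with 22 and needs no late oxidation.

**Alternative 3: twofold palladium carbonylative lactonisation.**
- Disconnection: C8a–C1 with C1–O2, and C8a'–C1' with C1'–O2'.
- Forward key step: dibromide A7, which carries both erythro side chains and the ether, is carbonylated twice with intramolecular capture by the C3 and C3' hydroxyls, giving the protected bis-lactone A6.
- For: both lactone rings close in one operation, and phthalide formation is excluded because only the C3 and C3' hydroxyls are free. This end game is shorter than the chosen one, which needs bromination, methoxycarbonylation and a separate lactonisation.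
- Against: it leaves the central problem untouched. The C4–O–C6' ether must already be in A7, made by substitution at the hindered benzylic carbon, and hexasubstituted ring B must be assembled by stepwise arene substitution. Two di-ortho-substituted, electron-rich aryl bromides must both undergo oxidative addition.
- Comparison: alternative 3 is stronger on end-game brevity. In the chosen route ring B is born with its carboxyl carbon and with the ether oxygen in place, so only one carbonylation is needed, on ring A.

Key step: step 18

## Route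

Assumption: Zn(BH4)2 is used as a freshly prepared ether solution, and alkynyl ether 14 is not stored but taken directly into step 18.

Step 1
Reactants: 1 methyl (R)-lactate
Product: 2 methyl (2R)-2-(methoxymethoxy)propanoate
Conditions: MOMCl, i-Pr2NEt, CH2Cl2, 0 °C to rt
Reagents that add atoms: chloromethyl methyl ether, COCCl
Why: O-alkylation of the secondary alcohol with an α-chloro ether under amine base does not touch the stereocentre; the acetal oxygen later serves as the chelating group in both reductions.

Step 2
Reactants: 2 methyl (2R)-2-(methoxymethoxy)propanoate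
Product: 3 (2R)-N-methoxy-2-(methoxymethoxy)-N-methylpropanamide
Conditions: MeNHOMe·HCl, i-PrMgCl, THF, −20 to 0 °C
Reagents that add atoms: N,O-dimethylhydroxylamine hydrochloride, CNOC.Cl
Why: Aminolysis of the ester by the magnesium amide gives the Weinreb amide at low temperature without enolisation, so the α-centre stays R.

Step 3
Reactants: 4 2-methoxyresorcinol
Product: 5 2-methoxy-1,3-bis(methoxymethoxy)benzene
Conditions: MOMCl, i-Pr2NEt, CH2Cl2, 0 °C to rt
Reagents that add atoms: chloromethyl methyl ether, COCCl
Why: Twofold phenol O-alkylation; the acetals withstand the organolithium, hydride and KH steps and are removed together in step 21.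

Step 4
Reactants: 5 2-methoxy-1,3-bis(methoxymethoxy)benzene
Product: 7 5-iodo-2-methoxy-1,3-bis(methoxymethoxy)benzene, via arylboronic pinacol ester 6 (not isolated)
Conditions: [Ir(OMe)(cod)]2 (cat.), 4,4'-di-tert-butyl-2,2'-bipyridine, B2pin2, THF, 80 °C; then CuI (cat.), 1,10-phenanthroline, KI, MeOH–H2O, air, 80 °C
Reagents that add atoms: potassium iodide, [K+].[I-]
Why: Iridium-catalysed C–H borylation is governed by sterics and goes to the only C–H with no ortho substituent, the position meta to both acetal oxygens that electrophilic substitution cannot reach; copper-catalysed iododeboronation in neutral aqueous methanol then replaces boron by iodine at the same carbon and leaves the acetals intact.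

Step 5
Reactants: 7 5-iodo-2-methoxy-1,3-bis(methoxymethoxy)benzene; 3 (2R)-N-methoxy-2-(methoxymethoxy)-N-methylpropanamide
Product: 9 (2R)-1-[4-methoxy-3,5-bis(methoxymethoxy)phenyl]-2-(methoxymethoxy)propan-1-one, via aryllithium 8 (not isolated)
Conditions: n-BuLi, THF, −78 °C; then 3, −78 to 0 °C; aq. NH4Cl
Reagents that add atoms: none
Why: Iodine–lithium exchange followed by Weinreb ketone synthesis; the chelated tetrahedral adduct prevents over-addition and keeps the α-centre from enolising until the quench.

Step 6
Reactants: 9 (2R)-1-[4-methoxy-3,5-bis(methoxymethoxy)phenyl]-2-(methoxymethoxy)propan-1-one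
Product: 10 (1S,2R)-1-[4-methoxy-3,5-bis(methoxymethoxy)phenyl]-2-(methoxymethoxy)propan-1-ol
Conditions: Zn(BH4)2, Et2O, −30 to 0 °C; aq. NH4Cl
Reagents that add atoms: none
Why: Cram-chelate reduction: zinc bridges the carbonyl oxygen and the α-acetal oxygen, and hydride enters from the face of the α-hydrogen, opposite the methyl group, which gives the anti (erythro) alcohol with C1 = S, the configuration of C4.

Step 7
Reactants: 10 (1S,2R)-1-[4-methoxy-3,5-bis(methoxymethoxy)phenyl]-2-(methoxymethoxy)propan-1-ol
Product: 11 5-{(1S,2R)-1-[(E)-1,2-dichloroethenyloxy]-2-(methoxymethoxy)propyl}-2-methoxy-1,3-bis(methoxymethoxy)benzene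
Conditions: KH, THF, 0 °C; then Cl2C=CHCl, −50 °C to rt
Reagents that add atoms: trichloroethylene, ClC=C(Cl)Cl
Why: The potassium alkoxide adds anti to dichloroacetylene formed in the flask from trichloroethylene, the established route to 1,2-dichlorovinyl ethers of secondary alcohols; the oxygen is the nucleophile, so C4 keeps its configuration.

Step 8
Reactants: 11 5-{(1S,2R)-1-[(E)-1,2-dichloroethenyloxy]-2-(methoxymethoxy)propyl}-2-methoxy-1,3-bis(methoxymethoxy)benzene
Product: 14 5-[(1S,2R)-1-(ethynyloxy)-2-(methoxymethoxy)propyl]-2-methoxy-1,3-bis(methoxymethoxy)benzene, via chloroethynyl ether 12 (not isolated), via lithium acetylide 13 (not isolated)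
Conditions: n-BuLi (excess), Et2O, −78 to −40 °C; then MeOH, −78 °C; cold filtration through basic alumina
Reagents that add atoms: none
Why: Base-induced loss of HCl and chlorine–lithium exchange give the lithiated alkynyl ether, which is protonated cold; this is the standard conversion of dichlorovinyl ethers into terminal 1-alkynyl ethers, and the non-acidic cold work-up avoids hydration and rearrangement.

Step 9
Reactants: 3 (2R)-N-methoxy-2-(methoxymethoxy)-N-methylpropanamide
Product: 15 (2R)-1-(furan-2-yl)-2-(methoxymethoxy)propan-1-one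
Conditions: furan, n-BuLi, THF, 0 °C; then 3, −78 to 0 °C; aq. NH4Cl
Reagents that add atoms: furan, c1ccoc1
Why: Weinreb ketone synthesis with 2-furyllithium; the furyl group is a masked carboxyl group that tolerates the reduction and silylation that follow.

Step 10
Reactants: 15 (2R)-1-(furan-2-yl)-2-(methoxymethoxy)propan-1-one
Product: 16 (1R,2R)-1-(furan-2-yl)-2-(methoxymethoxy)propan-1-ol
Conditions: Zn(BH4)2, Et2O, −30 °C; aq. NH4Cl
Reagents that add atoms: none
Why: The same zinc chelate as in step 6 directs hydride to the face of the α-hydrogen and gives the anti alcohol; the descriptor at C1 reads R only because furyl outranks the side chain, and the spatial arrangement is that of 10.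

Step 11
Reactants: 16 (1R,2R)-1-(furan-2-yl)-2-(methoxymethoxy)propan-1-ol
Product: 17 tert-butyl{[(1R,2R)-1-(furan-2-yl)-2-(methoxymethoxy)propoxy]}diphenylsilane
Conditions: TBDPSCl, imidazole, DMAP (cat.), DMF, 40 °C
Reagents that add atoms: tert-butyl(chloro)diphenylsilane, CC(C)(C)[Si](Cl)(c1ccccc1)c1ccccc1
Why: Imidazole-mediated silylation of the secondary alcohol; the diphenylsilyl ether is the most acid-stable common silyl group, so it should outlast the acetals in step 21 and keep the C4' oxygen from lactonising.

Step 12
Reactants: 17 tert-butyl{[(1R,2R)-1-(furan-2-yl)-2-(methoxymethoxy)propoxy]}diphenylsilane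
Product: 19 (2R,3R)-2-(tert-butyldiphenylsilyloxy)-3-(methoxymethoxy)butanoic acid, via acyl formate 18 (not isolated)
Conditions: O3, CH2Cl2–MeOH, −78 °C; then Me2S, −78 °C to rt; H2O
Reagents that add atoms: ozone, [O-][O+]=O
Why: Ozonolysis of both furan double bonds excises three ring carbons and leaves the former C2 as a mixed formic anhydride that hydrolyses to the acid; the stereocentres are not involved.

Step 13
Reactants: 19 (2R,3R)-2-(tert-butyldiphenylsilyloxy)-3-(methoxymethoxy)butanoic acid
Product: 21 methyl (4R,5R)-4-(tert-butyldiphenylsilyloxy)-5-(methoxymethoxy)-3-oxohexanoate, via acyl imidazolide 20 (not isolated)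
Conditions: CDI, THF, rt; then KO2CCH2CO2Me, MgCl2, Et3N, THF–MeCN, rt to 45 °C; aq. citric acid
Reagents that add atoms: potassium methyl malonate, [K+].[O-]C(=O)CC(=O)OC
Why: Decarboxylative Claisen condensation of the acyl imidazolide with the magnesium malonate half ester gives the β-keto ester under nearly neutral conditions that do not epimerise the α-silyloxy centre.

Step 14
Reactants: 22 dimethyl methoxymalonate
Product: 23 2-methoxy-3-methoxy-3-oxopropanoic acid (racemic)
Conditions: KOH (one equiv.), MeOH, 0 °C to rt; then aq. HCl, 0 °C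
Reagents that add atoms: potassium hydroxide, [K+].[OH-]
Why: Monosaponification of a malonic diester stops after the first ester because the carboxylate deactivates the second; the stereocentre is racemic and becomes sp2 in the pyrone.

Step 15
Reactants: 23 2-methoxy-3-methoxy-3-oxopropanoic acid
Product: 24 methyl 3-chloro-2-methoxy-3-oxopropanoate (racemic)
Conditions: (COCl)2, DMF (cat.), CH2Cl2, 0 °C to rt
Reagents that add atoms: oxalyl chloride, ClC(=O)C(=O)Cl
Why: Acid chloride formation through the Vilsmeier-type chloroiminium species; the crude chloride is used at once.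

Step 16
Reactants: 21 methyl (4R,5R)-4-(tert-butyldiphenylsilyloxy)-5-(methoxymethoxy)-3-oxohexanoate; 24 methyl 3-chloro-2-methoxy-3-oxopropanoate
Product: 26 methyl 6-[(1R,2R)-1-(tert-butyldiphenylsilyloxy)-2-(methoxymethoxy)propyl]-4-hydroxy-3-methoxy-2-oxo-2H-pyran-5-carboxylate, via triketo diester 25 (not isolated)
Conditions: MgCl2, pyridine, CH2Cl2, 0 °C to rt; then DBU, PhMe, 60 °C; aq. citric acid
Reagents that add atoms: none
Why: Magnesium-mediated C-acylation of the β-keto ester at its central carbon is followed by enol lactonisation of the side-chain ketone oxygen onto the methoxymalonyl ester with loss of methanol, the usual closure of 3,5-dioxo esters to 4-hydroxy-2-pyrones; the central carbon is the most acidic site, so the silyloxy-bearing centre is not deprotonated.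

Step 17
Reactants: 26 methyl 6-[(1R,2R)-1-(tert-butyldiphenylsilyloxy)-2-(methoxymethoxy)propyl]-4-hydroxy-3-methoxy-2-oxo-2H-pyran-5-carboxylate
Product: 27 methyl 6-[(1R,2R)-1-(tert-butyldiphenylsilyloxy)-2-(methoxymethoxy)propyl]-3-methoxy-4-(methoxymethoxy)-2-oxo-2H-pyran-5-carboxylate
Conditions: MOMCl, i-Pr2NEt, CH2Cl2, 0 °C
Reagents that add atoms: chloromethyl methyl ether, COCCl
Why: O-alkylation of the vinylogous acid with a hard electrophile occurs at O4 and gives the 4-alkoxy-2-pyrone; C3 is blocked, so C-alkylation cannot compete.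

Step 18
Reactants: 27 methyl 6-[(1R,2R)-1-(tert-butyldiphenylsilyloxy)-2-(methoxymethoxy)propyl]-3-methoxy-4-(methoxymethoxy)-2-oxo-2H-pyran-5-carboxylate; 14 5-[(1S,2R)-1-(ethynyloxy)-2-(methoxymethoxy)propyl]-2-methoxy-1,3-bis(methoxymethoxy)benzene
Product: 29 methyl 6-[(1S,2R)-1-(tert-butyldiphenylsilyloxy)-2-(methoxymethoxy)propyl]-3-methoxy-4-{(1S,2R)-1-[4-methoxy-3,5-bis(methoxymethoxy)phenyl]-2-(methoxymethoxy)propoxy}-2-(methoxymethoxy)benzoate, via oxabicyclooctadienone 28 (not isolated)
Conditions: 2,6-di-tert-butyl-4-methylpyridine (cat.), CH2Cl2, 12 kbar, 25 °C; then PhMe, 60 °C, 1 atm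
Reagents that add atoms: none
Why: This is an inverse-electron-demand Diels–Alder reaction in which the HOMO of 14, largest on the terminal CH, meets the LUMO of 27, whose C6 is the electrophilic terminus (β to the C5 ester and vinylogous to the lactone carbonyl), so the CH carbon bonds to pyrone C6 (C4a'–C5') and the oxygen-bearing carbon to pyrone C3 (C6'–C7') in a concerted, asynchronous suprafacial [4+2] addition. The closest known reaction type is the cycloaddition of ester-substituted 2-pyrones with alkoxyalkynes, ynamines or ketene acetals followed by loss of CO2. The six-membered carbocycle closes by this intermolecular [4+2] mode as part of the 2-oxabicyclo[2.2.2]octadienone 28, and retro-[4+2] extrusion of the lactone bridge as CO2 on gentle warming makes it aromatic ring B. No stereocentre is created: the two bridgehead centres of 28 are transient, both facial adducts converge on 29, and the four existing centres lie away from the reacting atoms, so the C4–O bond is carried through with its configuration. The step needs head-to-tail regioselectivity, which the matched polarisation of both partners secures because the reverse orientation would pair the nucleophilic CH with the donor-substituted C3. It also needs chemoselectivity over the unimolecular decay of 14 (retro-ene loss of a ketene, [3,3] shift into the electron-rich benzyl ring); pressure accelerates the bimolecular addition, with its strongly negative activation volume, but not these rearrangements, so the addition is run at 25 °C. The hindered pyridine keeps the medium free of acid and so prevents hydration of 14.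

Step 19
Reactants: 29 the ring B benzoate of step 18
Product: 30 methyl 4-{(1S,2R)-1-[2-bromo-4-methoxy-3,5-bis(methoxymethoxy)phenyl]-2-(methoxymethoxy)propoxy}-6-[(1S,2R)-1-(tert-butyldiphenylsilyloxy)-2-(methoxymethoxy)propyl]-3-methoxy-2-(methoxymethoxy)benzoate
Conditions: NBS, NaHCO3, MeCN, −20 to 0 °C, dark
Reagents that add atoms: N-bromosuccinimide, O=C1CCC(=O)N1Br
Why: Electrophilic aromatic bromination should go to ring A, whose two equivalent free positions are each ortho and para to an acetal oxygen and whose ring has no acceptor; the single free C5'–H of ring B is wedged between the silyloxy-bearing branch and the bulky ether, and that ring is deactivated by its ester.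

Step 20
Reactants: 30 the ring A bromide of step 19
Product: 31 methyl 6-[(1S,2R)-1-(tert-butyldiphenylsilyloxy)-2-(methoxymethoxy)propyl]-3-methoxy-4-{(1S,2R)-1-[4-methoxy-2-(methoxycarbonyl)-3,5-bis(methoxymethoxy)phenyl]-2-(methoxymethoxy)propoxy}-2-(methoxymethoxy)benzoate
Conditions: Pd(OAc)2 (cat.), Xantphos, CO (1 atm), MeOH, Et3N, PhMe, 80 °C
Reagents that add atoms: carbon monoxide, [C-]#[O+]; methanol, CO
Why: Palladium-catalysed alkoxycarbonylation: oxidative addition of the aryl bromide to zerovalent palladium, CO insertion and methanolysis of the acyl complex; the wide-bite-angle diphosphine allows ortho-substituted aryl bromides to react at atmospheric pressure, and the weak amine base leaves esters, acetals and the silyl ether untouched.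

Step 21
Reactants: 31 the bis(methyl ester) of step 20
Product: 32 (3R,4S)-4-{[(3R,4S)-4-(tert-butyldiphenylsilyloxy)-8-hydroxy-7-methoxy-3-methyl-1-oxo-3,4-dihydro-1H-isochromen-6-yl]oxy}-6,8-dihydroxy-7-methoxy-3-methyl-3,4-dihydro-1H-isochromen-1-one
Conditions: HCl (2 M in MeOH), THF, 40 °C
Reagents that add atoms: none
Why: Acid-catalysed acetal exchange removes all five methoxymethyl groups as dimethoxymethane, and the freed C3 and C3' hydroxyls close the two six-membered lactones on the neighbouring methyl esters by transesterification; the C4 oxygen is an ether and the C4' oxygen is still silylated, so no five-membered lactone can form and no stereocentre is touched.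

Step 22
Reactants: 32 the silyl-protected bis-lactone of step 21
Product: 33 (3R,4S)-4-{[(3R,4S)-4,8-dihydroxy-7-methoxy-3-methyl-1-oxo-3,4-dihydro-1H-isochromen-6-yl]oxy}-6,8-dihydroxy-7-methoxy-3-methyl-3,4-dihydro-1H-isochromen-1-one (CNP0139537.5)
Conditions: HF·pyridine, pyridine, THF, 0 °C to rt
Reagents that add atoms: none
Why: Fluoride cleaves the Si–O bond under weakly acidic, non-basic conditions, so the freed 4'-alkoxide is never present and translactonisation to the phthalide is avoided.

## Compound list

1 | methyl (R)-lactate | C[C@@H](O)C(=O)OC | starting material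
2 | methyl (2R)-2-(methoxymethoxy)propanoate | C[C@@H](OCOC)C(=O)OC | intermediate
3 | (2R)-N-methoxy-2-(methoxymethoxy)-N-methylpropanamide | C[C@@H](OCOC)C(=O)N(C)OC | intermediate
4 | 2-methoxyresorcinol | COc1c(O)cccc1O | starting material
5 | 2-methoxy-1,3-bis(methoxymethoxy)benzene | COCOc1cccc(OCOC)c1OC | intermediate
6 | 2-[4-methoxy-3,5-bis(methoxymethoxy)phenyl]-4,4,5,5-tetramethyl-1,3,2-dioxaborolane | COCOc1cc(B2OC(C)(C)C(C)(C)O2)cc(OCOC)c1OC | intermediate (not isolated)
7 | 5-iodo-2-methoxy-1,3-bis(methoxymethoxy)benzene | COCOc1cc(I)cc(OCOC)c1OC | intermediate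
8 | [4-methoxy-3,5-bis(methoxymethoxy)phenyl]lithium | [Li]c1cc(OCOC)c(OC)c(OCOC)c1 | intermediate (not isolated)
9 | (2R)-1-[4-methoxy-3,5-bis(methoxymethoxy)phenyl]-2-(methoxymethoxy)propan-1-one | C[C@@H](OCOC)C(=O)c1cc(OCOC)c(OC)c(OCOC)c1 | intermediate
10 | (1S,2R)-1-[4-methoxy-3,5-bis(methoxymethoxy)phenyl]-2-(methoxymethoxy)propan-1-ol | O[C@@H](c1cc(OCOC)c(OC)c(OCOC)c1)[C@@H](C)OCOC | intermediate
11 | 5-{(1S,2R)-1-[(E)-1,2-dichloroethenyloxy]-2-(methoxymethoxy)propyl}-2-methoxy-1,3-bis(methoxymethoxy)benzene | Cl/C=C(/Cl)O[C@@H](c1cc(OCOC)c(OC)c(OCOC)c1)[C@@H](C)OCOC | intermediate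
12 | 5-[(1S,2R)-1-(chloroethynyloxy)-2-(methoxymethoxy)propyl]-2-methoxy-1,3-bis(methoxymethoxy)benzene | ClC#CO[C@@H](c1cc(OCOC)c(OC)c(OCOC)c1)[C@@H](C)OCOC | intermediate (not isolated)
13 | lithium acetylide of 14 (lithium on the terminal alkyne carbon) | [Li]C#CO[C@@H](c1cc(OCOC)c(OC)c(OCOC)c1)[C@@H](C)OCOC | intermediate (not isolated)
14 | 5-[(1S,2R)-1-(ethynyloxy)-2-(methoxymethoxy)propyl]-2-methoxy-1,3-bis(methoxymethoxy)benzene | C#CO[C@@H](c1cc(OCOC)c(OC)c(OCOC)c1)[C@@H](C)OCOC | intermediate
15 | (2R)-1-(furan-2-yl)-2-(methoxymethoxy)propan-1-one | C[C@@H](OCOC)C(=O)c1ccco1 | intermediate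
16 | (1R,2R)-1-(furan-2-yl)-2-(methoxymethoxy)propan-1-ol | O[C@@H](c1ccco1)[C@@H](C)OCOC | intermediate
17 | tert-butyl{[(1R,2R)-1-(furan-2-yl)-2-(methoxymethoxy)propoxy]}diphenylsilane | CC(C)(C)[Si](c1ccccc1)(c1ccccc1)O[C@@H](c1ccco1)[C@@H](C)OCOC | intermediate
18 | formic (2R,3R)-2-(tert-butyldiphenylsilyloxy)-3-(methoxymethoxy)butanoic anhydride | O=COC(=O)[C@H](O[Si](c1ccccc1)(c1ccccc1)C(C)(C)C)[C@@H](C)OCOC | intermediate (not isolated)
19 | (2R,3R)-2-(tert-butyldiphenylsilyloxy)-3-(methoxymethoxy)butanoic acid | OC(=O)[C@H](O[Si](c1ccccc1)(c1ccccc1)C(C)(C)C)[C@@H](C)OCOC | intermediate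
20 | (2R,3R)-2-(tert-butyldiphenylsilyloxy)-1-(1H-imidazol-1-yl)-3-(methoxymethoxy)butan-1-one | O=C([C@H](O[Si](c1ccccc1)(c1ccccc1)C(C)(C)C)[C@@H](C)OCOC)n1ccnc1 | intermediate (not isolated)
21 | methyl (4R,5R)-4-(tert-butyldiphenylsilyloxy)-5-(methoxymethoxy)-3-oxohexanoate | COC(=O)CC(=O)[C@H](O[Si](c1ccccc1)(c1ccccc1)C(C)(C)C)[C@@H](C)OCOC | intermediate
22 | dimethyl methoxymalonate | COC(C(=O)OC)C(=O)OC | starting material
23 | 2-methoxy-3-methoxy-3-oxopropanoic acid (racemic) | COC(C(=O)O)C(=O)OC | intermediate
24 | methyl 3-chloro-2-methoxy-3-oxopropanoate (racemic) | COC(C(=O)Cl)C(=O)OC | intermediate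
25 | dimethyl 2-[(2R,3R)-2-(tert-butyldiphenylsilyloxy)-3-(methoxymethoxy)butanoyl]-4-methoxy-3-oxopentanedioate (mixture of tautomers and epimers at C2 and C4) | COC(=O)C(OC)C(=O)C(C(=O)OC)C(=O)[C@H](O[Si](c1ccccc1)(c1ccccc1)C(C)(C)C)[C@@H](C)OCOC | intermediate (not isolated)
26 | methyl 6-[(1R,2R)-1-(tert-butyldiphenylsilyloxy)-2-(methoxymethoxy)propyl]-4-hydroxy-3-methoxy-2-oxo-2H-pyran-5-carboxylate | COC(=O)C1=C([C@H](O[Si](c2ccccc2)(c2ccccc2)C(C)(C)C)[C@@H](C)OCOC)OC(=O)C(OC)=C1O | intermediate
27 | methyl 6-[(1R,2R)-1-(tert-butyldiphenylsilyloxy)-2-(methoxymethoxy)propyl]-3-methoxy-4-(methoxymethoxy)-2-oxo-2H-pyran-5-carboxylate | COC(=O)C1=C([C@H](O[Si](c2ccccc2)(c2ccccc2)C(C)(C)C)[C@@H](C)OCOC)OC(=O)C(OC)=C1OCOC | intermediate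
28 | 2-oxabicyclo[2.2.2]octa-5,7-dien-3-one adduct of 27 and 14 (both bridgehead epimers; bridgeheads are pyrone C3 with OMe and pyrone C6 with the unit B side chain) | O=C1OC2([C@H](O[Si](c3ccccc3)(c3ccccc3)C(C)(C)C)[C@@H](C)OCOC)C=C(O[C@@H](c3cc(OCOC)c(OC)c(OCOC)c3)[C@@H](C)OCOC)C1(OC)C(OCOC)=C2C(=O)OC | intermediate (not isolated)
29 | methyl 6-[(1S,2R)-1-(tert-butyldiphenylsilyloxy)-2-(methoxymethoxy)propyl]-3-methoxy-4-{(1S,2R)-1-[4-methoxy-3,5-bis(methoxymethoxy)phenyl]-2-(methoxymethoxy)propoxy}-2-(methoxymethoxy)benzoate | COC(=O)c1c(OCOC)c(OC)c(O[C@@H](c2cc(OCOC)c(OC)c(OCOC)c2)[C@@H](C)OCOC)cc1[C@H](O[Si](c2ccccc2)(c2ccccc2)C(C)(C)C)[C@@H](C)OCOC | intermediate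
30 | methyl 4-{(1S,2R)-1-[2-bromo-4-methoxy-3,5-bis(methoxymethoxy)phenyl]-2-(methoxymethoxy)propoxy}-6-[(1S,2R)-1-(tert-butyldiphenylsilyloxy)-2-(methoxymethoxy)propyl]-3-methoxy-2-(methoxymethoxy)benzoate | COC(=O)c1c(OCOC)c(OC)c(O[C@@H](c2cc(OCOC)c(OC)c(OCOC)c2Br)[C@@H](C)OCOC)cc1[C@H](O[Si](c2ccccc2)(c2ccccc2)C(C)(C)C)[C@@H](C)OCOC | intermediate
31 | methyl 6-[(1S,2R)-1-(tert-butyldiphenylsilyloxy)-2-(methoxymethoxy)propyl]-3-methoxy-4-{(1S,2R)-1-[4-methoxy-2-(methoxycarbonyl)-3,5-bis(methoxymethoxy)phenyl]-2-(methoxymethoxy)propoxy}-2-(methoxymethoxy)benzoate | COC(=O)c1c(OCOC)c(OC)c(O[C@@H](c2cc(OCOC)c(OC)c(OCOC)c2C(=O)OC)[C@@H](C)OCOC)cc1[C@H](O[Si](c2ccccc2)(c2ccccc2)C(C)(C)C)[C@@H](C)OCOC | intermediate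
32 | (3R,4S)-4-{[(3R,4S)-4-(tert-butyldiphenylsilyloxy)-8-hydroxy-7-methoxy-3-methyl-1-oxo-3,4-dihydro-1H-isochromen-6-yl]oxy}-6,8-dihydroxy-7-methoxy-3-methyl-3,4-dihydro-1H-isochromen-1-one | COc1c(O)cc2c(c1O)C(=O)O[C@H](C)[C@H]2Oc1cc2c(c(O)c1OC)C(=O)O[C@H](C)[C@H]2O[Si](c1ccccc1)(c1ccccc1)C(C)(C)C | intermediate
33 | (3R,4S)-4-{[(3R,4S)-4,8-dihydroxy-7-methoxy-3-methyl-1-oxo-3,4-dihydro-1H-isochromen-6-yl]oxy}-6,8-dihydroxy-7-methoxy-3-methyl-3,4-dihydro-1H-isochromen-1-one (CNP0139537.5) | COc1c(O)cc2c(c1O)C(=O)O[C@H](C)[C@H]2Oc1cc2c(c(O)c1OC)C(=O)O[C@H](C)[C@H]2O | target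

## Step count and least certain steps

Total step count: 22. Longest linear sequence: 14 steps (steps 1, 2, 9 to 13 and 16 to 22).

**Step 18 (key step).**
- What may go wrong: the cycloaddition may be too slow to outrun the unimolecular decay of 14. Pyrone 27 is tetrasubstituted and carries two oxygen donors on the diene, which raise its LUMO. Alkynyl ether 14 can lose a ketene by retro-ene reaction, rearrange by a [3,3] shift into its electron-rich benzyl ring, or be hydrated by traces of acid.
- Fallback, setting out from 27 and 9 and coming back at 29: the C6' oxygen is brought in by a more nucleophilic, robust two-carbon partner, and the C4–O bond is then made by substitution.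
  - Pyrone 27 is heated in toluene with 1,1-bis(trimethylsilyloxy)ethene F1, made from trimethylsilyl acetate, LiN(i-Pr)2 and Me3SiCl. Cycloaddition in the same orientation, loss of CO2 and elimination of trimethylsilanol should give, after aqueous work-up, the phenol methyl 6-[(1S,2R)-1-(tert-butyldiphenylsilyloxy)-2-(methoxymethoxy)propyl]-4-hydroxy-3-methoxy-2-(methoxymethoxy)benzoate F2.
  - Ketone 9 is reduced under Felkin–Anh control with K[HB(s-Bu)3] in THF at −78 °C to the threo alcohol (1R,2R)-1-[4-methoxy-3,5-bis(methoxymethoxy)phenyl]-2-(methoxymethoxy)propan-1-ol F3.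
  - Mitsunobu coupling of F2 with F3 (PPh3, diisopropyl azodicarboxylate, PhMe, 0 °C) inverts the benzylic carbon and gives 29.

**Step 16.**
- What may go wrong: the α-methoxy acid chloride 24 has an acidic α-hydrogen and may be consumed by ketene formation or O-acylation instead of C-acylation, or the triketo diester 25 may cyclise sluggishly.
- Fallback, setting out from 19 and 23 and coming back at 25: the roles of the two partners are exchanged.
  - Half-acid 23 is homologated (CDI, then KO2CCH2CO2Me, MgCl2, Et3N) to dimethyl 2-methoxy-3-oxopentanedioate F5.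
  - Acid 19 is converted with 1-chloro-N,N,2-trimethylprop-1-en-1-amine in CH2Cl2 at 0 °C into (2R,3R)-2-(tert-butyldiphenylsilyloxy)-3-(methoxymethoxy)butanoyl chloride F4.
  - Magnesium-mediated C-acylation of F5 at its unsubstituted methylene carbon with F4 (MgCl2, pyridine, CH2Cl2) gives the same triketo diester 25, which DBU closes to 26.

**Step 19.**
- What may go wrong: loss of site selectivity, with bromination at C5' of ring B or twofold bromination, because that position is also ortho and para to ring oxygens.
- Fallback, setting out from 10 and coming back at 31: the halogen is placed on ring A while it is the only arene, as a chloride, which survives the alkyllithium of step 8.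
  - Alcohol 10 is chlorinated with N-chlorosuccinimide in MeCN to (1S,2R)-1-[2-chloro-4-methoxy-3,5-bis(methoxymethoxy)phenyl]-2-(methoxymethoxy)propan-1-ol F6.
  - KH and trichloroethylene give its (E)-1,2-dichloroethenyl ether F7.
  - n-BuLi and then MeOH give 2-chloro-1-[(1S,2R)-1-(ethynyloxy)-2-(methoxymethoxy)propyl]-4-methoxy-3,5-bis(methoxymethoxy)benzene F8.
  - Cycloaddition of F8 with 27 under the conditions of step 18 gives the chloro analogue of 30, methyl 4-{(1S,2R)-1-[2-chloro-4-methoxy-3,5-bis(methoxymethoxy)phenyl]-2-(methoxymethoxy)propoxy}-6-[(1S,2R)-1-(tert-butyldiphenylsilyloxy)-2-(methoxymethoxy)propyl]-3-methoxy-2-(methoxymethoxy)benzoate F9.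
  - Methoxycarbonylation of the aryl chloride (Pd(OAc)2, 1,3-bis(dicyclohexylphosphino)propane, CO, MeOH, K2CO3, 110 °C) gives 31.

**Step 21.**
- What may go wrong: protic acid may ionise the benzylic C4–O bond, whose cation is stabilised by ring A and can be captured by the ortho ester. The silyl group may also be lost before the C3' acetal, which would open the way to a five-membered lactone.
- Fallback, setting out from 30 and coming back at 32: the acetals are removed without protic acid before the carboxyl carbon is introduced, and carbonylation closes the ring A lactone directly.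
  - Bromide 30 is treated with Me3SiOTf and 2,2'-bipyridyl in CH2Cl2 at 0 °C and then with water to give methyl 4-[(1S,2R)-1-(2-bromo-3,5-dihydroxy-4-methoxyphenyl)-2-hydroxypropoxy]-6-[(1S,2R)-1-(tert-butyldiphenylsilyloxy)-2-hydroxypropyl]-2-hydroxy-3-methoxybenzoate F10.
  - Carbonylation of F10 (Pd(OAc)2, Xantphos, CO, Et3N, PhMe–MeCN, 80 °C) closes the ring A lactone by intramolecular capture of the acyl palladium species by the C3 hydroxyl. The ring B hydroxy ester lactonises under the same amine and heat, which gives 32.

## Further compounds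

F1 | step 18 | 1,1-bis(trimethylsilyloxy)ethene | C=C(O[Si](C)(C)C)O[Si](C)(C)C
F2 | step 18 | methyl 6-[(1S,2R)-1-(tert-butyldiphenylsilyloxy)-2-(methoxymethoxy)propyl]-4-hydroxy-3-methoxy-2-(methoxymethoxy)benzoate | COC(=O)c1c(OCOC)c(OC)c(O)cc1[C@H](O[Si](c2ccccc2)(c2ccccc2)C(C)(C)C)[C@@H](C)OCOC
F3 | step 18 | (1R,2R)-1-[4-methoxy-3,5-bis(methoxymethoxy)phenyl]-2-(methoxymethoxy)propan-1-ol | O[C@H](c1cc(OCOC)c(OC)c(OCOC)c1)[C@@H](C)OCOC
F4 | step 16 | (2R,3R)-2-(tert-butyldiphenylsilyloxy)-3-(methoxymethoxy)butanoyl chloride | ClC(=O)[C@H](O[Si](c1ccccc1)(c1ccccc1)C(C)(C)C)[C@@H](C)OCOC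
F5 | step 16 | dimethyl 2-methoxy-3-oxopentanedioate (racemic) | COC(=O)CC(=O)C(OC)C(=O)OC
F6 | step 19 | (1S,2R)-1-[2-chloro-4-methoxy-3,5-bis(methoxymethoxy)phenyl]-2-(methoxymethoxy)propan-1-ol | O[C@@H](c1cc(OCOC)c(OC)c(OCOC)c1Cl)[C@@H](C)OCOC
F7 | step 19 | 2-chloro-1-{(1S,2R)-1-[(E)-1,2-dichloroethenyloxy]-2-(methoxymethoxy)propyl}-4-methoxy-3,5-bis(methoxymethoxy)benzene | Cl/C=C(/Cl)O[C@@H](c1cc(OCOC)c(OC)c(OCOC)c1Cl)[C@@H](C)OCOC
F8 | step 19 | 2-chloro-1-[(1S,2R)-1-(ethynyloxy)-2-(methoxymethoxy)propyl]-4-methoxy-3,5-bis(methoxymethoxy)benzene | C#CO[C@@H](c1cc(OCOC)c(OC)c(OCOC)c1Cl)[C@@H](C)OCOC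
F9 | step 19 | methyl 4-{(1S,2R)-1-[2-chloro-4-methoxy-3,5-bis(methoxymethoxy)phenyl]-2-(methoxymethoxy)propoxy}-6-[(1S,2R)-1-(tert-butyldiphenylsilyloxy)-2-(methoxymethoxy)propyl]-3-methoxy-2-(methoxymethoxy)benzoate | COC(=O)c1c(OCOC)c(OC)c(O[C@@H](c2cc(OCOC)c(OC)c(OCOC)c2Cl)[C@@H](C)OCOC)cc1[C@H](O[Si](c2ccccc2)(c2ccccc2)C(C)(C)C)[C@@H](C)OCOC
F10 | step 21 | methyl 4-[(1S,2R)-1-(2-bromo-3,5-dihydroxy-4-methoxyphenyl)-2-hydroxypropoxy]-6-[(1S,2R)-1-(tert-butyldiphenylsilyloxy)-2-hydroxypropyl]-2-hydroxy-3-methoxybenzoate | COC(=O)c1c(O)c(OC)c(O[C@@H](c2cc(O)c(OC)c(O)c2Br)[C@@H](C)O)cc1[C@H](O[Si](c2ccccc2)(c2ccccc2)C(C)(C)C)[C@@H](C)O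
A1 | alternative 1 | (3R,4S)-4-{[(3R,4S)-4-(tert-butyldimethylsilyloxy)-7-methoxy-8-(methoxymethoxy)-3-methyl-1-oxo-3,4-dihydro-1H-isochromen-6-yl]oxy}-7-methoxy-6,8-bis(methoxymethoxy)-3-methyl-3,4-dihydro-1H-isochromen-1-ol | COc1c(OCOC)cc2c(c1OCOC)C(O)O[C@H](C)[C@H]2Oc1cc2c(c(OCOC)c1OC)C(=O)O[C@H](C)[C@H]2O[Si](C)(C)C(C)(C)C
A2 | alternative 1 | 2-({[(3R,4S)-4-(tert-butyldimethylsilyloxy)-7-methoxy-8-(methoxymethoxy)-3-methyl-1-oxo-3,4-dihydro-1H-isochromen-6-yl]oxy}methyl)-5-methoxy-4,6-bis(methoxymethoxy)benzaldehyde | COc1c(OCOC)cc(COc2cc3c(c(OCOC)c2OC)C(=O)O[C@H](C)[C@H]3O[Si](C)(C)C(C)(C)C)c(C=O)c1OCOC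
A3 | alternative 1 | acetaldehyde | CC=O
A4 | alternative 2 | (3R,4S)-6-{[(3R,4S)-6-acetoxy-8-hydroxy-7-methoxy-3-methyl-1-oxo-3,4-dihydro-1H-isochromen-4-yl]oxy}-8-hydroxy-7-methoxy-3-methyl-1-oxo-3,4-dihydro-1H-isochromen-4-yl acetate | COc1c(OC(C)=O)cc2c(c1O)C(=O)O[C@H](C)[C@H]2Oc1cc2c(c(O)c1OC)C(=O)O[C@H](C)[C@H]2OC(C)=O
A5 | alternative 2 | (3R,4S)-6-{[(3R,4S)-6-acetoxy-7-methoxy-3-methyl-1-oxo-3,4-dihydro-1H-isochromen-4-yl]oxy}-7-methoxy-3-methyl-1-oxo-3,4-dihydro-1H-isochromen-4-yl acetate | COc1c(OC(C)=O)cc2c(c1)C(=O)O[C@H](C)[C@H]2Oc1cc2c(cc1OC)C(=O)O[C@H](C)[C@H]2OC(C)=O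
A6 | alternative 3 | (3R,4S)-4-{[(3R,4S)-4-(tert-butyldimethylsilyloxy)-7-methoxy-8-(methoxymethoxy)-3-methyl-1-oxo-3,4-dihydro-1H-isochromen-6-yl]oxy}-7-methoxy-6,8-bis(methoxymethoxy)-3-methyl-3,4-dihydro-1H-isochromen-1-one | COc1c(OCOC)cc2c(c1OCOC)C(=O)O[C@H](C)[C@H]2Oc1cc2c(c(OCOC)c1OC)C(=O)O[C@H](C)[C@H]2O[Si](C)(C)C(C)(C)C
A7 | alternative 3 | (1S,2R)-1-[2-bromo-4-methoxy-3,5-bis(methoxymethoxy)phenyl]-1-{4-bromo-5-[(1S,2R)-1-(tert-butyldimethylsilyloxy)-2-hydroxypropyl]-2-methoxy-3-(methoxymethoxy)phenoxy}propan-2-ol | COc1c(OCOC)cc([C@H](Oc2cc([C@H](O[Si](C)(C)C(C)(C)C)[C@@H](C)O)c(Br)c(OCOC)c2OC)[C@@H](C)O)c(Br)c1OCOC
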